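## Retrosynthetic overview

- Target 19 → (global O-debenzylation) tetrabenzyl flavanone 18 → (flavanone C3–C4 bond, key step) formyl aryl 1-arylvinyl ether 17.
- 17 → (aryl–O bond, Chan–Lam alkenylation) salicylaldehyde 12 + alkenylboronate 16; 12 → (ortho-formylation, desilylation) biaryl 9.
- 9 → (flavone C3–ring D bond, Negishi) 3-iodoflavone 4 + arylzinc 8 from 3,5-bis(benzyloxy)phenol; ring D is symmetrical at this stage, so its para oxygen is singled out without a regiochemical question.
- Ring order: flavone rings A, C and B are bought intact (1); ring D comes from phenol 5 and ring E from ketone 13; ring F (the dihydropyranone) is the only ring made, closed in the key step.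
- Enabling feature: in ring F, O1 sits directly on the stereogenic C2, so cutting C3–C4 leaves an aryl enol ether whose C2=C3 bond (1,1-disubstituted, no allylic hydrogen) lies ortho to a formyl group on C4a. Adding the formyl C–H across it makes the ring, the ketone and the C2 stereocentre at once.

Key step: step 10

Remark: the stereocentre is read from the structure as (2R) at C2 of the flavanone; the flavone C3–flavanone C6 axis carries no descriptor and is taken as rotationally labile, so it is not controlled.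

## Route

Step 1
Reactants: 1 5-hydroxy-7-methoxy-2-(4-methoxyphenyl)-4H-chromen-4-one (apigenin 7,4'-dimethyl ether)
Product: 2 5-(benzyloxy)-7-methoxy-2-(4-methoxyphenyl)-4H-chromen-4-one
Conditions: BnBr, K2CO3, n-Bu4NI (cat.), DMF, 80 °C
Reagents that add atoms: benzyl bromide, BrCc1ccccc1
Why: Williamson etherification; the chelated 5-OH is the only acidic group and is alkylated under forcing carbonate conditions, which masks it for the organometallic steps.

Step 2
Reactants: 2 5-(benzyloxy)-7-methoxy-2-(4-methoxyphenyl)-4H-chromen-4-one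
Product: 4 5-(benzyloxy)-3-iodo-7-methoxy-2-(4-methoxyphenyl)-4H-chromen-4-one, via 3-lithioflavone 3 (not isolated)
Conditions: LiN(iPr)2, THF, −78 °C; then I2, −78 °C to rt
Reagents that add atoms: iodine, II
Why: Carbonyl-directed deprotonation of the vinylic C3–H of the chromone and iodinolysis of the vinyllithium should place iodine at C3 only, avoiding electrophilic iodination of the electron-rich ring A.

Step 3
Reactants: 5 3,5-bis(benzyloxy)phenol
Product: 6 [3,5-bis(benzyloxy)phenoxy]tri(propan-2-yl)silane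
Conditions: TIPSCl, imidazole, DMF, rt
Reagents that add atoms: chlorotri(propan-2-yl)silane, CC(C)[Si](Cl)(C(C)C)C(C)C
Why: Silylation of the phenol; the bulky silyl ether marks this oxygen as different from the two benzyl ethers and shields its two ortho positions in the next step.

Step 4
Reactants: 6 [3,5-bis(benzyloxy)phenoxy]tri(propan-2-yl)silane; 4 5-(benzyloxy)-3-iodo-7-methoxy-2-(4-methoxyphenyl)-4H-chromen-4-one
Product: 9 5-(benzyloxy)-3-[2,6-bis(benzyloxy)-4-(triisopropylsilyloxy)phenyl]-7-methoxy-2-(4-methoxyphenyl)-4H-chromen-4-one, via aryllithium 7 (not isolated), via arylzinc chloride 8 (not isolated)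
Conditions: n-BuLi, THF, 0 °C; ZnCl2, 0 °C to rt; then 4, Pd2(dba)3 (2.5 mol %), RuPhos (10 mol %), THF, 65 °C
Reagents that add atoms: none
Why: Directed ortho-lithiation at the one position flanked by two benzyloxy groups, transmetalation to zinc and Negishi coupling with the α-iodoenone, using a dialkylbiarylphosphine suited to di-ortho-substituted arylzincs; ring D is symmetrical, so only one isomer can form.

Step 5
Reactants: 9 5-(benzyloxy)-3-[2,6-bis(benzyloxy)-4-(triisopropylsilyloxy)phenyl]-7-methoxy-2-(4-methoxyphenyl)-4H-chromen-4-one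
Product: 10 5-(benzyloxy)-3-[2,6-bis(benzyloxy)-4-hydroxyphenyl]-7-methoxy-2-(4-methoxyphenyl)-4H-chromen-4-one
Conditions: n-Bu4NF, THF, 0 °C; aq NH4Cl
Reagents that add atoms: none
Why: Fluoride-induced cleavage of the aryl silyl ether should free the single phenol of ring D while all benzyl and methyl ethers stay.

Step 6
Reactants: 10 5-(benzyloxy)-3-[2,6-bis(benzyloxy)-4-hydroxyphenyl]-7-methoxy-2-(4-methoxyphenyl)-4H-chromen-4-one
Product: 12 2,4-bis(benzyloxy)-3-[5-(benzyloxy)-7-methoxy-2-(4-methoxyphenyl)-4-oxo-4H-chromen-3-yl]-6-hydroxybenzaldehyde, via hydroxymethylphenol 11 (not isolated)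
Conditions: MgCl2, Et3N, (CH2O)n, MeCN, reflux; then aq HCl
Reagents that add atoms: paraformaldehyde (reacts as formaldehyde), C=O
Why: Magnesium-phenoxide-directed ortho-formylation (Casnati–Skattebøl): formaldehyde is delivered only ortho to the free OH, a second formaldehyde oxidises the benzylic alkoxide, and the two ortho positions are equivalent.

Step 7
Reactants: 13 1-[4-(benzyloxy)phenyl]ethan-1-one
Product: 15 1-[4-(benzyloxy)phenyl]ethenyl trifluoromethanesulfonate, via potassium enolate 14 (not isolated)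
Conditions: KN(SiMe3)2, THF, −78 °C; then PhNTf2, −78 to 0 °C
Reagents that add atoms: N-phenylbis(trifluoromethanesulfonimide), O=S(=O)(N(c1ccccc1)S(=O)(=O)C(F)(F)F)C(F)(F)F
Why: O-sulfonylation of the ketone enolate (only one enolisable side) should give the 1-arylvinyl triflate.

Step 8
Reactants: 15 1-[4-(benzyloxy)phenyl]ethenyl trifluoromethanesulfonate
Product: 16 2-{1-[4-(benzyloxy)phenyl]ethenyl}-4,4,5,5-tetramethyl-1,3,2-dioxaborolane
Conditions: B2pin2, PdCl2(PPh3)2 (3 mol %), PPh3 (6 mol %), KOPh, toluene, 50 °C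
Reagents that add atoms: bis(pinacolato)diboron, CC1(C)OB(OC1(C)C)B1OC(C)(C)C(C)(C)O1
Why: Miyaura borylation of an alkenyl triflate keeps the 1,1-disubstituted alkene and should give a storable alkenylboronate.

Step 9
Reactants: 12 2,4-bis(benzyloxy)-3-[5-(benzyloxy)-7-methoxy-2-(4-methoxyphenyl)-4-oxo-4H-chromen-3-yl]-6-hydroxybenzaldehyde; 16 2-{1-[4-(benzyloxy)phenyl]ethenyl}-4,4,5,5-tetramethyl-1,3,2-dioxaborolane
Product: 17 2,4-bis(benzyloxy)-3-[5-(benzyloxy)-7-methoxy-2-(4-methoxyphenyl)-4-oxo-4H-chromen-3-yl]-6-({1-[4-(benzyloxy)phenyl]ethenyl}oxy)benzaldehyde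
Conditions: Cu(OAc)2 (2 equiv), Et3N, 4 Å molecular sieves, CH2Cl2, dry air, rt
Reagents that add atoms: none
Why: Chan–Lam–Evans oxidative C–O coupling of the only free phenol with the alkenylboronate should form the aryl 1-arylvinyl ether under conditions mild enough for the aldehyde.

Step 10
Reactants: 17 2,4-bis(benzyloxy)-3-[5-(benzyloxy)-7-methoxy-2-(4-methoxyphenyl)-4-oxo-4H-chromen-3-yl]-6-({1-[4-(benzyloxy)phenyl]ethenyl}oxy)benzaldehyde
Product: 18 (2R)-5,7-bis(benzyloxy)-6-[5-(benzyloxy)-7-methoxy-2-(4-methoxyphenyl)-4-oxo-4H-chromen-3-yl]-2-[4-(benzyloxy)phenyl]-2,3-dihydro-4H-chromen-4-one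
Conditions: [Rh(cod)Cl]2 (2.5 mol %), (R)-DTBM-SEGPHOS (5.5 mol %), NaB[3,5-(CF3)2C6H3]4 (5 mol %), THF, 60 °C
Reagents that add atoms: none
Why: Proposed new method: a cationic monovalent rhodium bisphosphine complex should add oxidatively into the formyl C–H bond of 17, the ortho enol ether then inserts into Rh–H with hydride going to the oxygen-bearing carbon (future C2) and rhodium to the terminal CH2 (future C3), and C–C reductive elimination from the seven-membered acyl-alkyl rhodacycle forms the C3–C4 bond. The closest known reaction type is the enantioselective rhodium-catalysed intramolecular alkene hydroacylation of 2-(1-arylvinyl)benzaldehydes to 3-arylindanones and of ortho-(2-substituted allyl)benzaldehydes to 3-substituted tetralones; this is its oxa-analogue, and aryl vinyl ethers have not been shown in this role. Ring F (O1–C2–C3–C4–C4a–C8a) is closed in a formal 6-endo-trig mode, the acyl carbon being delivered to the alkene terminus. The single new stereocentre C2 is set by the axially chiral bisphosphine, which discriminates the two enol-ether faces during reversible hydride insertion and turnover-limiting reductive elimination; the (R)-ligand is written, and its mirror image is used if a first run shows the 2S sense. The step needs endo over exo regioselectivity (the exo path would require a tertiary alkyl–rhodium bond and a quaternary centre in a five-membered benzofuranone, which is sterically disfavoured), hydroacylation over decarbonylation (favoured by the alkene held next to the acyl hydride) and no alkene isomerisation (the enol ether has no allylic hydrogen). The neutral, base-free conditions should leave the benzyl ethers, the flavone and the base-sensitive C2 centre untouched.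

Step 11
Reactants: 18 (2R)-5,7-bis(benzyloxy)-6-[5-(benzyloxy)-7-methoxy-2-(4-methoxyphenyl)-4-oxo-4H-chromen-3-yl]-2-[4-(benzyloxy)phenyl]-2,3-dihydro-4H-chromen-4-one
Product: 19 (2R)-5,7-dihydroxy-6-[5-hydroxy-7-methoxy-2-(4-methoxyphenyl)-4-oxo-4H-chromen-3-yl]-2-(4-hydroxyphenyl)-2,3-dihydro-4H-chromen-4-one (CNP0292254.1)
Conditions: H2 (1 atm), 10% Pd/C, EtOAc–MeOH, rt
Reagents that add atoms: none
Why: Catalytic hydrogenolysis of the four benzyl ethers under neutral conditions should not epimerise C2 and should leave the methyl ethers, the tetrasubstituted chromone alkene and the chelated aryl ketone intact.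

## Compound list

1 | 5-hydroxy-7-methoxy-2-(4-methoxyphenyl)-4H-chromen-4-one | COc1ccc(-c2oc3cc(OC)cc(O)c3c(=O)c2)cc1 | starting material
2 | 5-(benzyloxy)-7-methoxy-2-(4-methoxyphenyl)-4H-chromen-4-one | COc1ccc(-c2oc3cc(OC)cc(OCc4ccccc4)c3c(=O)c2)cc1 | intermediate
3 | [5-(benzyloxy)-7-methoxy-2-(4-methoxyphenyl)-4-oxo-4H-chromen-3-yl]lithium (not isolated) | COc1ccc(-c2oc3cc(OC)cc(OCc4ccccc4)c3c(=O)c2[Li])cc1 | intermediate
4 | 5-(benzyloxy)-3-iodo-7-methoxy-2-(4-methoxyphenyl)-4H-chromen-4-one | COc1ccc(-c2oc3cc(OC)cc(OCc4ccccc4)c3c(=O)c2I)cc1 | intermediate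
5 | 3,5-bis(benzyloxy)phenol | Oc1cc(OCc2ccccc2)cc(OCc2ccccc2)c1 | starting material
6 | [3,5-bis(benzyloxy)phenoxy]tri(propan-2-yl)silane | CC(C)[Si](Oc1cc(OCc2ccccc2)cc(OCc2ccccc2)c1)(C(C)C)C(C)C | intermediate
7 | [2,6-bis(benzyloxy)-4-(triisopropylsilyloxy)phenyl]lithium (not isolated) | [Li]c1c(OCc2ccccc2)cc(O[Si](C(C)C)(C(C)C)C(C)C)cc1OCc1ccccc1 | intermediate
8 | [2,6-bis(benzyloxy)-4-(triisopropylsilyloxy)phenyl]zinc chloride (not isolated) | Cl[Zn]c1c(OCc2ccccc2)cc(O[Si](C(C)C)(C(C)C)C(C)C)cc1OCc1ccccc1 | intermediate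
9 | 5-(benzyloxy)-3-[2,6-bis(benzyloxy)-4-(triisopropylsilyloxy)phenyl]-7-methoxy-2-(4-methoxyphenyl)-4H-chromen-4-one | COc1ccc(-c2oc3cc(OC)cc(OCc4ccccc4)c3c(=O)c2-c2c(OCc3ccccc3)cc(O[Si](C(C)C)(C(C)C)C(C)C)cc2OCc2ccccc2)cc1 | intermediate
10 | 5-(benzyloxy)-3-[2,6-bis(benzyloxy)-4-hydroxyphenyl]-7-methoxy-2-(4-methoxyphenyl)-4H-chromen-4-one | COc1ccc(-c2oc3cc(OC)cc(OCc4ccccc4)c3c(=O)c2-c2c(OCc3ccccc3)cc(O)cc2OCc2ccccc2)cc1 | intermediate
11 | 5-(benzyloxy)-3-[2,6-bis(benzyloxy)-4-hydroxy-3-(hydroxymethyl)phenyl]-7-methoxy-2-(4-methoxyphenyl)-4H-chromen-4-one (present as its magnesium salt, not isolated) | COc1ccc(-c2oc3cc(OC)cc(OCc4ccccc4)c3c(=O)c2-c2c(OCc3ccccc3)c(CO)c(O)cc2OCc2ccccc2)cc1 | intermediate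
12 | 2,4-bis(benzyloxy)-3-[5-(benzyloxy)-7-methoxy-2-(4-methoxyphenyl)-4-oxo-4H-chromen-3-yl]-6-hydroxybenzaldehyde | COc1ccc(-c2oc3cc(OC)cc(OCc4ccccc4)c3c(=O)c2-c2c(OCc3ccccc3)c(C=O)c(O)cc2OCc2ccccc2)cc1 | intermediate
13 | 1-[4-(benzyloxy)phenyl]ethan-1-one | CC(=O)c1ccc(OCc2ccccc2)cc1 | starting material
14 | potassium 1-[4-(benzyloxy)phenyl]ethen-1-olate (not isolated) | [K+].[O-]C(=C)c1ccc(OCc2ccccc2)cc1 | intermediate
15 | 1-[4-(benzyloxy)phenyl]ethenyl trifluoromethanesulfonate | C=C(OS(=O)(=O)C(F)(F)F)c1ccc(OCc2ccccc2)cc1 | intermediate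
16 | 2-{1-[4-(benzyloxy)phenyl]ethenyl}-4,4,5,5-tetramethyl-1,3,2-dioxaborolane | C=C(B1OC(C)(C)C(C)(C)O1)c1ccc(OCc2ccccc2)cc1 | intermediate
17 | 2,4-bis(benzyloxy)-3-[5-(benzyloxy)-7-methoxy-2-(4-methoxyphenyl)-4-oxo-4H-chromen-3-yl]-6-({1-[4-(benzyloxy)phenyl]ethenyl}oxy)benzaldehyde | COc1ccc(-c2oc3cc(OC)cc(OCc4ccccc4)c3c(=O)c2-c2c(OCc3ccccc3)c(C=O)c(OC(=C)c3ccc(OCc4ccccc4)cc3)cc2OCc2ccccc2)cc1 | intermediate
18 | (2R)-5,7-bis(benzyloxy)-6-[5-(benzyloxy)-7-methoxy-2-(4-methoxyphenyl)-4-oxo-4H-chromen-3-yl]-2-[4-(benzyloxy)phenyl]-2,3-dihydro-4H-chromen-4-one | COc1ccc(-c2oc3cc(OC)cc(OCc4ccccc4)c3c(=O)c2-c2c(OCc3ccccc3)cc3c(c2OCc2ccccc2)C(=O)C[C@H](c2ccc(OCc4ccccc4)cc2)O3)cc1 | intermediate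
19 | (2R)-5,7-dihydroxy-6-[5-hydroxy-7-methoxy-2-(4-methoxyphenyl)-4-oxo-4H-chromen-3-yl]-2-(4-hydroxyphenyl)-2,3-dihydro-4H-chromen-4-one | COc1ccc(-c2oc3cc(OC)cc(O)c3c(=O)c2-c2c(O)cc3c(c2O)C(=O)C[C@H](c2ccc(O)cc2)O3)cc1 | target

## Step count and risks

Total step count: 11. Longest linear sequence: 8 steps (steps 1, 2, 4, 5, 6, 9, 10, 11).

Steps most likely to fail:

1. Step 10 (proposed new method). Decarbonylation of the acyl rhodium hydride may outrun insertion of the electron-rich enol ether, or the insertion may proceed with poor facial discrimination. The fallback forms the same C3–C4 bond by known carbene catalysis with the stereocentre put in beforehand; it sets out from 12 and returns at 18. Corey–Bakshi–Shibata reduction of purchased 2-bromo-1-[4-(benzyloxy)phenyl]ethan-1-one with the (R)-methyl oxazaborolidine and BH3·SMe2 would give (1R)-1-[4-(benzyloxy)phenyl]-2-bromoethan-1-ol F1. Mitsunobu etherification of the acidic ortho-formyl phenol 12 with F1 (PPh3, DIAD, THF, 0 °C) should proceed with inversion to 2,4-bis(benzyloxy)-3-[5-(benzyloxy)-7-methoxy-2-(4-methoxyphenyl)-4-oxo-4H-chromen-3-yl]-6-{(1S)-1-[4-(benzyloxy)phenyl]-2-bromoethoxy}benzaldehyde F2. An N-heterocyclic carbene (triazolium precatalyst, Cs2CO3, dioxane) would then turn the formyl group into a Breslow intermediate that displaces the primary bromide intramolecularly, the known carbene-catalysed aldehyde–alkyl halide cyclisation to chroman-4-ones, giving 18.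

2. Step 9. The salicylaldehyde unit may sequester copper as a chelate, and the hindered alkenylboronate may be protodeboronated or oxidised before C–O bond formation. The fallback reverses the polarity of the coupling; it sets out from 12 and returns at 17. Phenol 12 would be coupled with the electrophilic enol triflate 15, already made in step 7, under zerovalent palladium catalysis (Pd2(dba)3, 2-(di-tert-butylphosphino)biphenyl, K3PO4, toluene, 80–100 °C), the known route to aryl enol ethers from vinyl triflates and phenols. No new compound is needed.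

3. Step 4. Transmetalation and reductive elimination at the doubly ortho-substituted arylzinc may be slow, so that protodemetalation of 8 and reduction of iodide 4 take over. The fallback reverses the roles of the two halves; it sets out from 2 and 6 and returns at 9. Lithiation of 6 as in step 4 and quenching with iodine would give {[3,5-bis(benzyloxy)-4-iodophenyl]oxy}tri(propan-2-yl)silane F3. Direct C3–H zincation of flavone 2 with TMPZnCl·LiCl (THF, rt) would give [5-(benzyloxy)-7-methoxy-2-(4-methoxyphenyl)-4-oxo-4H-chromen-3-yl]zinc chloride F4, the less hindered nucleophile. Negishi coupling of F4 with F3 (Pd2(dba)3, SPhos, THF, 65 °C) would give 9.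

Further compounds
F1 | step 10 | (1R)-1-[4-(benzyloxy)phenyl]-2-bromoethan-1-ol | O[C@@H](CBr)c1ccc(OCc2ccccc2)cc1
F2 | step 10 | 2,4-bis(benzyloxy)-3-[5-(benzyloxy)-7-methoxy-2-(4-methoxyphenyl)-4-oxo-4H-chromen-3-yl]-6-{(1S)-1-[4-(benzyloxy)phenyl]-2-bromoethoxy}benzaldehyde | COc1ccc(-c2oc3cc(OC)cc(OCc4ccccc4)c3c(=O)c2-c2c(OCc3ccccc3)c(C=O)c(O[C@H](CBr)c3ccc(OCc4ccccc4)cc3)cc2OCc2ccccc2)cc1
F0 | step 9 | none | none
F3 | step 4 | {[3,5-bis(benzyloxy)-4-iodophenyl]oxy}tri(propan-2-yl)silane | CC(C)[Si](Oc1cc(OCc2ccccc2)c(I)c(OCc2ccccc2)c1)(C(C)C)C(C)C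
F4 | step 4 | [5-(benzyloxy)-7-methoxy-2-(4-methoxyphenyl)-4-oxo-4H-chromen-3-yl]zinc chloride | COc1ccc(-c2oc3cc(OC)cc(OCc4ccccc4)c3c(=O)c2[Zn]Cl)cc1
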